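**Strategy**

The 14-membered ring is numbered C1 (stereocentre) to C14 through the Z alkene C3=C4, the carboxyl-bearing C7=C8 and the E alkene C11=C12; C15 is the exocyclic alkene carbon on C1. The ring is opened at C2–C3. If the methylene on C15 is traded for oxygen, C2 becomes the β-carbon of that ketone and lies next to C3, so a cyclopropanol built from C15, C1 and C2 can act as a masked ketone homoenolate. Its palladium-mediated ring-opening and coupling with a Z-alkenyl iodide at C3 forms C2–C3, closes the macrocycle and unveils the C15 ketone in one operation. The precursor is a linear (1R,2R)-cis-1,2-dialkylcyclopropanol whose long arm carries the E alkene, the E-enoate and a terminal Z-iodoalkene.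

Key step: step 11

Assumption: in step 3 the enantiomer of the TADDOL titanate is chosen to favour the (1R,2R)-cyclopropanol; a pilot run shows which one does.

Remark: methylalumination and iodination of a terminal alkyne would place iodine trans to the chain (E), so the Z-iodoalkene is made by carbocupration of propyne (step 7). The cyclopropanol is carried as its triethylsilyl ether through the two carbanion steps and released just before cyclisation.

**Route**

Step 1
Reactants: 1 hex-1-en-5-yne; 2 oxirane
Product: 5 (3E)-4-methylocta-3,7-dien-1-ol, via alkenyldimethylalane 3 (not isolated), via lithium alkenylalanate 4 (not isolated)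
Conditions: AlMe3, Cp2ZrCl2 (20 mol %), CH2Cl2, 0 °C → rt; volatiles removed; n-BuLi, hexane, −78 → 0 °C; 2, THF, −78 °C → rt
Reagents that add atoms: trimethylaluminium, C[Al](C)C
Why: Zirconium-catalysed methylalumination (Negishi carboalumination) adds methyl and aluminium syn across the terminal alkyne far faster than across the isolated alkene, and the derived alanate opens oxirane with retention, so the syn addition fixes the E geometry of C11=C12.

Step 2
Reactants: 5 (3E)-4-methylocta-3,7-dien-1-ol
Product: 7 (5E)-8-chloro-5-methylocta-1,5-diene, via mesylate 6 (not isolated)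
Conditions: MsCl, Et3N, CH2Cl2, 0 °C; then LiCl, DMF, 60 °C
Reagents that add atoms: lithium chloride, [Li+].[Cl-]
Why: Sulfonylation and SN2 displacement by chloride turn the primary alcohol into a chloride that is inert to the magnesium and titanium reagents of step 3 and can be activated later by halide exchange.

Step 3
Reactants: 7 (5E)-8-chloro-5-methylocta-1,5-diene; 8 ethyl 5-methylhex-4-enoate
Product: 9 (1R,2R)-2-[(3E)-6-chloro-3-methylhex-3-en-1-yl]-1-(4-methylpent-3-en-1-yl)cyclopropan-1-ol
Conditions: Ti(OiPr)2[TADDOLate] (pre-formed, 1.2 equiv, whichever enantiomer leads to the 1R,2R product), 8 (1.5 equiv), c-C5H9MgCl (slow addition), THF, 0 °C → rt; then chiral-phase SFC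
Reagents that add atoms: none
Why: Kulinkovich hydroxycyclopropanation in its alkene-exchange form, in which the titanacyclopropane made from c-C5H9MgCl exchanges cyclopentene for the monosubstituted alkene of 7 only and couples with ester 8 to the usual cis-1,2-dialkylcyclopropanol, while the TADDOLate ligand biases the alkene face to set C1 as R (C15 follows from the cis relationship) and chromatography on a chiral phase removes residual minor enantiomer.

Step 4
Reactants: 9 (1R,2R)-2-[(3E)-6-chloro-3-methylhex-3-en-1-yl]-1-(4-methylpent-3-en-1-yl)cyclopropan-1-ol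
Product: 10 {[(1R,2R)-2-[(3E)-6-chloro-3-methylhex-3-en-1-yl]-1-(4-methylpent-3-en-1-yl)cyclopropyl]oxy}triethylsilane
Conditions: TESOTf, 2,6-lutidine, CH2Cl2, −78 → 0 °C
Reagents that add atoms: triethylsilyl trifluoromethanesulfonate, CC[Si](CC)(CC)OS(=O)(=O)C(F)(F)F
Why: Silylation of the tertiary cyclopropanol with a silyl triflate and a hindered base masks the base-labile cyclopropanol before the two carbanion steps.

Step 5
Reactants: 10 {[(1R,2R)-2-[(3E)-6-chloro-3-methylhex-3-en-1-yl]-1-(4-methylpent-3-en-1-yl)cyclopropyl]oxy}triethylsilane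
Product: 11 triethyl{[(1R,2R)-2-[(3E)-6-iodo-3-methylhex-3-en-1-yl]-1-(4-methylpent-3-en-1-yl)cyclopropyl]oxy}silane
Conditions: NaI, NaHCO3, 2-butanone, 80 °C
Reagents that add atoms: sodium iodide, [Na+].[I-]
Why: Finkelstein halide exchange, driven by precipitation of NaCl, gives the primary iodide under neutral conditions that leave the siloxycyclopropane and the alkenes untouched.

Step 6
Reactants: 11 triethyl{[(1R,2R)-2-[(3E)-6-iodo-3-methylhex-3-en-1-yl]-1-(4-methylpent-3-en-1-yl)cyclopropyl]oxy}silane; 12 methyl 2-(diethoxyphosphoryl)acetate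
Product: 13 methyl (5E)-2-(diethoxyphosphoryl)-6-methyl-8-[(1R,2R)-2-(4-methylpent-3-en-1-yl)-2-(triethylsilyloxy)cyclopropyl]oct-5-enoate (both C2 epimers)
Conditions: NaH, 12 (3 equiv), DMF, 0 → 50 °C
Reagents that add atoms: none
Why: SN2 C-alkylation of the soft sodium phosphonoacetate by the primary iodide, with excess 12 suppressing double alkylation; the new centre (ring C8) forms as an epimer mixture that is of no consequence because it becomes sp2 in step 9.

Step 7
Reactants: 14 2-(2-bromoethyl)-1,3-dioxolane; 15 propyne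
Product: 18 2-[(3Z)-4-iodo-3-methylbut-3-en-1-yl]-1,3-dioxolane, via Grignard reagent 16 (not isolated), via alkenylcopper 17 (not isolated)
Conditions: Mg, THF, 25 °C; CuBr·SMe2, Et2O/SMe2, −45 °C; 15, −25 °C; I2, THF, −50 → 0 °C
Reagents that add atoms: iodine, II
Why: Normant carbocupration adds the alkylcopper syn across propyne with carbon at the internal position, so copper and then iodine end up cis to the new chain and trans to the methyl group, which is the Z geometry required at C3=C4.

Step 8
Reactants: 18 2-[(3Z)-4-iodo-3-methylbut-3-en-1-yl]-1,3-dioxolane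
Product: 19 (4Z)-5-iodo-4-methylpent-4-enal
Conditions: 2 M HCl, THF, rt → 40 °C
Reagents that add atoms: water, O
Why: Acid-catalysed acetal hydrolysis frees the aldehyde, and the iodoalkene is stable to aqueous acid and keeps its geometry.

Step 9
Reactants: 13 methyl (5E)-2-(diethoxyphosphoryl)-6-methyl-8-[(1R,2R)-2-(4-methylpent-3-en-1-yl)-2-(triethylsilyloxy)cyclopropyl]oct-5-enoate; 19 (4Z)-5-iodo-4-methylpent-4-enal
Product: 20 methyl (2E,6Z)-7-iodo-6-methyl-2-{(3E)-4-methyl-6-[(1R,2R)-2-(4-methylpent-3-en-1-yl)-2-(triethylsilyloxy)cyclopropyl]hex-3-en-1-yl}hepta-2,6-dienoate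
Conditions: NaH, THF, 0 °C → rt
Reagents that add atoms: none
Why: Horner–Wadsworth–Emmons olefination of an α-alkylated phosphonoacetate with an unhindered aldehyde should give mainly the E-enoate (ester trans to the C6 chain) through reversible addition and elimination from the less crowded oxaphosphetane, and any Z isomer is removed by chromatography.

Step 10
Reactants: 20 methyl (2E,6Z)-7-iodo-6-methyl-2-{(3E)-4-methyl-6-[(1R,2R)-2-(4-methylpent-3-en-1-yl)-2-(triethylsilyloxy)cyclopropyl]hex-3-en-1-yl}hepta-2,6-dienoate
Product: 21 methyl (2E,6Z)-2-{(3E)-6-[(1R,2R)-2-hydroxy-2-(4-methylpent-3-en-1-yl)cyclopropyl]-4-methylhex-3-en-1-yl}-7-iodo-6-methylhepta-2,6-dienoate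
Conditions: TBAF, AcOH, THF, 0 °C → rt
Reagents that add atoms: none
Why: Fluoride-induced desilylation, buffered with acetic acid so that the liberated cyclopropanol does not ring-open, releases the cyclisation precursor, which is used at once.

Step 11
Reactants: 21 methyl (2E,6Z)-2-{(3E)-6-[(1R,2R)-2-hydroxy-2-(4-methylpent-3-en-1-yl)cyclopropyl]-4-methylhex-3-en-1-yl}-7-iodo-6-methylhepta-2,6-dienoate
Product: 22 methyl (1(14)E,4E,8R,10Z)-5,11-dimethyl-8-(5-methylhex-4-enoyl)cyclotetradeca-1(14),4,10-triene-1-carboxylate
Conditions: Pd(OAc)2 (10 mol %), XPhos (20 mol %), Cs2CO3, toluene, 80 °C, syringe-pump addition of 21 (final 2 mM)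
Reagents that add atoms: none
Why: Proposed new method: Pd(OAc)2 and XPhos give zerovalent palladium, which inserts into the C3–I bond without touching the Z geometry; the carbonate then swaps iodide for the cyclopropanol oxygen, the resulting divalent palladium alkoxide relieves ring strain by β-carbon elimination at C15–C2, and the alkyl(alkenyl)palladium so formed eliminates reductively to join C2 and C3. The closest known chemistry is the intermolecular palladium-catalysed ring-opening coupling of cyclopropanols with aryl and alkenyl halides to give β-substituted ketones, whose large-ring intramolecular version has not been demonstrated. The 14-membered carbocycle is closed end-to-end by C(sp3)–C(sp2) reductive elimination from a 15-membered palladacycle, and slow addition at high dilution keeps this ahead of oligomerisation. No stereocentre is formed: C1 keeps its R configuration because none of its bonds is broken and the heterogeneous carbonate in toluene should not enolise the new ketone. Three selectivities are needed: cleavage of C15–C2 and not C15–C1, which the unsubstituted CH2 corner of the cyclopropane directs; reductive elimination ahead of β-hydride loss from C1, which the bulky electron-rich biarylphosphine promotes; and capture of the alkenylpalladium by the alkoxide ahead of its 5-exo insertion into the C7=C8 enoate, which is disfavoured because that alkene is trisubstituted and the iodide-bound palladium in a non-polar solvent has no free coordination site.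

Step 12
Reactants: 22 methyl (1(14)E,4E,8R,10Z)-5,11-dimethyl-8-(5-methylhex-4-enoyl)cyclotetradeca-1(14),4,10-triene-1-carboxylate
Product: 23 methyl (1(14)E,4E,8R,10Z)-5,11-dimethyl-8-(6-methylhepta-1,5-dien-2-yl)cyclotetradeca-1(14),4,10-triene-1-carboxylate
Conditions: Zn, CH2Br2, TiCl4, THF/CH2Cl2, 0 °C → rt
Reagents that add atoms: dibromomethane, BrCBr
Why: Takai–Lombardo methylenation uses a non-basic, oxophilic gem-dimetallic reagent that converts the ketone into the 1,1-disubstituted alkene without enolising C1 and does not attack the conjugated ester.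

Step 13
Reactants: 23 methyl (1(14)E,4E,8R,10Z)-5,11-dimethyl-8-(6-methylhepta-1,5-dien-2-yl)cyclotetradeca-1(14),4,10-triene-1-carboxylate
Product: 24 (1(14)E,4E,8R,10Z)-5,11-dimethyl-8-(6-methylhepta-1,5-dien-2-yl)cyclotetradeca-1(14),4,10-triene-1-carboxylic acid
Conditions: LiOH, THF/MeOH/H2O, 40 °C; then 1 M HCl to pH 3, 0 °C
Reagents that add atoms: lithium hydroxide, [Li+].[OH-]
Why: Saponification of the methyl ester by acyl–oxygen cleavage, with C1 now allylic and non-acidic and the alkenes inert to aqueous hydroxide, gives the target acid.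

**Compound list**

1 | hex-1-en-5-yne | C=CCCC#C | starting material
2 | oxirane | C1CO1 | starting material
3 | dimethyl[(1E)-2-methylhexa-1,5-dien-1-yl]alumane | C=CCC/C(C)=C/[Al](C)C | intermediate
4 | lithium butyldimethyl[(1E)-2-methylhexa-1,5-dien-1-yl]aluminate | [Li+].C=CCC/C(C)=C/[Al-](C)(C)CCCC | intermediate
5 | (3E)-4-methylocta-3,7-dien-1-ol | C=CCC/C(C)=C/CCO | intermediate
6 | (3E)-4-methylocta-3,7-dien-1-yl methanesulfonate | C=CCC/C(C)=C/CCOS(C)(=O)=O | intermediate
7 | (5E)-8-chloro-5-methylocta-1,5-diene | C=CCC/C(C)=C/CCCl | intermediate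
8 | ethyl 5-methylhex-4-enoate | CCOC(=O)CCC=C(C)C | starting material
9 | (1R,2R)-2-[(3E)-6-chloro-3-methylhex-3-en-1-yl]-1-(4-methylpent-3-en-1-yl)cyclopropan-1-ol | O[C@]1(CCC=C(C)C)C[C@H]1CC/C(C)=C/CCCl | intermediate
10 | {[(1R,2R)-2-[(3E)-6-chloro-3-methylhex-3-en-1-yl]-1-(4-methylpent-3-en-1-yl)cyclopropyl]oxy}triethylsilane | CC[Si](CC)(CC)O[C@]1(CCC=C(C)C)C[C@H]1CC/C(C)=C/CCCl | intermediate
11 | triethyl{[(1R,2R)-2-[(3E)-6-iodo-3-methylhex-3-en-1-yl]-1-(4-methylpent-3-en-1-yl)cyclopropyl]oxy}silane | CC[Si](CC)(CC)O[C@]1(CCC=C(C)C)C[C@H]1CC/C(C)=C/CCI | intermediate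
12 | methyl 2-(diethoxyphosphoryl)acetate | CCOP(=O)(CC(=O)OC)OCC | starting material
13 | methyl (5E)-2-(diethoxyphosphoryl)-6-methyl-8-[(1R,2R)-2-(4-methylpent-3-en-1-yl)-2-(triethylsilyloxy)cyclopropyl]oct-5-enoate, both C2 epimers | CC[Si](CC)(CC)O[C@]1(CCC=C(C)C)C[C@H]1CC/C(C)=C/CCC(C(=O)OC)P(=O)(OCC)OCC | intermediate
14 | 2-(2-bromoethyl)-1,3-dioxolane | BrCCC1OCCO1 | starting material
15 | propyne | CC#C | starting material
16 | [2-(1,3-dioxolan-2-yl)ethyl]magnesium bromide | Br[Mg]CCC1OCCO1 | intermediate
17 | [(1Z)-4-(1,3-dioxolan-2-yl)-2-methylbut-1-en-1-yl]copper | [Cu]/C=C(/C)CCC1OCCO1 | intermediate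
18 | 2-[(3Z)-4-iodo-3-methylbut-3-en-1-yl]-1,3-dioxolane | I/C=C(/C)CCC1OCCO1 | intermediate
19 | (4Z)-5-iodo-4-methylpent-4-enal | O=CCC/C(C)=C\I | intermediate
20 | methyl (2E,6Z)-7-iodo-6-methyl-2-{(3E)-4-methyl-6-[(1R,2R)-2-(4-methylpent-3-en-1-yl)-2-(triethylsilyloxy)cyclopropyl]hex-3-en-1-yl}hepta-2,6-dienoate | CC[Si](CC)(CC)O[C@]1(CCC=C(C)C)C[C@H]1CC/C(C)=C/CC/C(C(=O)OC)=C\CC/C(C)=C\I | intermediate
21 | methyl (2E,6Z)-2-{(3E)-6-[(1R,2R)-2-hydroxy-2-(4-methylpent-3-en-1-yl)cyclopropyl]-4-methylhex-3-en-1-yl}-7-iodo-6-methylhepta-2,6-dienoate (cyclisation precursor) | O[C@]1(CCC=C(C)C)C[C@H]1CC/C(C)=C/CC/C(C(=O)OC)=C\CC/C(C)=C\I | intermediate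
22 | methyl (1(14)E,4E,8R,10Z)-5,11-dimethyl-8-(5-methylhex-4-enoyl)cyclotetradeca-1(14),4,10-triene-1-carboxylate (macrocyclic C15 ketone) | O=C(CCC=C(C)C)[C@H]1C/C=C(/C)CC/C=C(/C(=O)OC)CC/C=C(\C)CC1 | intermediate
23 | methyl (1(14)E,4E,8R,10Z)-5,11-dimethyl-8-(6-methylhepta-1,5-dien-2-yl)cyclotetradeca-1(14),4,10-triene-1-carboxylate | C=C(CCC=C(C)C)[C@H]1C/C=C(/C)CC/C=C(/C(=O)OC)CC/C=C(\C)CC1 | intermediate
24 | (1(14)E,4E,8R,10Z)-5,11-dimethyl-8-(6-methylhepta-1,5-dien-2-yl)cyclotetradeca-1(14),4,10-triene-1-carboxylic acid | C=C(CCC=C(C)C)[C@H]1C/C=C(/C)CC/C=C(/C(=O)O)CC/C=C(\C)CC1 | target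

**Step count and risks**

Total step count: 13. Longest linear sequence: 11 steps (steps 1–6 and 9–13, from hex-1-en-5-yne).

Steps most likely to fail:

1. Step 11 (Proposed new method). What may go wrong: the alkenylpalladium intermediate is diverted before the large ring closes. It can insert into the nearby enoate alkene, lose a β-hydride after ring-opening, or couple intermolecularly. Fallback, known chemistry throughout: the C2–C3 bond is made intermolecularly and the ring is closed at C7=C8 by a macrocyclic Horner–Wadsworth–Emmons reaction. The fallback sets out from cyclopropanol 9 and iodoalkene 18. Their palladium-catalysed ring-opening coupling (Pd(OAc)2, XPhos, Cs2CO3, toluene, 80 °C) should give the open-chain C15 ketone F1. Zn/CH2Br2/TiCl4 methylenation then gives the methylene compound F2, and NaI exchange gives the primary iodide F3. Alkylation of the sodium salt of 12 gives the phosphonate acetal F4, and aqueous acid hydrolysis of the dioxolane gives the phosphonate aldehyde F5. Intramolecular olefination under Masamune–Roush conditions (LiCl, DBU, MeCN, high dilution) closes the 14-membered ring and comes back to the route at 23.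

2. Step 3. What may go wrong: poor facial discrimination of the alkene by the chiral titanate, or slow exchange on the crowded titanium centre, so that too little single-enantiomer cyclopropanol is obtained. Fallback: classical resolution through covalent diastereomers. Setting out from 7 and 8, the hydroxycyclopropanation is run with achiral ClTi(OiPr)3 and c-C5H9MgCl, giving 9 together with the (1S,2S)-cyclopropanol F6. Acylation of the racemate with (1S)-camphanic chloride (pyridine, DMAP) gives the camphanate of 9 F7 and the camphanate of the (1S,2S)-cyclopropanol F8, which are separated by chromatography or crystallisation. Methanolysis of F7 (K2CO3, MeOH, 0 °C) comes back to the route at 9.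

3. Step 9. What may go wrong: incomplete E-selectivity in the elimination from the α-branched phosphonate adduct, leaving a share of Z-enoate that is hard to remove. Fallback: a stabilised Wittig reagent in place of the phosphonate. Setting out from iodide 11, alkylation of methyl (triphenylphosphoranylidene)acetate (2 equiv, MeCN, reflux) gives, after transylidation, the α-substituted stabilised ylide F9. Its Wittig reaction with aldehyde 19 (toluene, 80 °C, no added base) is E-selective for trisubstituted enoates and comes back to the route at 20.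

**Further compounds**

F1 | step 11 | (7R,9Z)-7-[(3E)-6-chloro-3-methylhex-3-en-1-yl]-12-(1,3-dioxolan-2-yl)-2,10-dimethyldodeca-2,9-dien-6-one (open-chain C15 ketone) | O=C(CCC=C(C)C)[C@@H](C/C=C(/C)CCC1OCCO1)CC/C(C)=C/CCCl
F2 | step 11 | methylene compound from F1 (C15 ketone replaced by C=CH2, C1 R) | C=C(CCC=C(C)C)[C@@H](C/C=C(/C)CCC1OCCO1)CC/C(C)=C/CCCl
F3 | step 11 | primary iodide from F2 | C=C(CCC=C(C)C)[C@@H](C/C=C(/C)CCC1OCCO1)CC/C(C)=C/CCI
F4 | step 11 | phosphonate acetal from F3 and 12 (epimers at the phosphonate carbon) | C=C(CCC=C(C)C)[C@@H](C/C=C(/C)CCC1OCCO1)CC/C(C)=C/CCC(C(=O)OC)P(=O)(OCC)OCC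
F5 | step 11 | phosphonate aldehyde from F4 | C=C(CCC=C(C)C)[C@@H](C/C=C(/C)CCC=O)CC/C(C)=C/CCC(C(=O)OC)P(=O)(OCC)OCC
F6 | step 3 | (1S,2S)-2-[(3E)-6-chloro-3-methylhex-3-en-1-yl]-1-(4-methylpent-3-en-1-yl)cyclopropan-1-ol | O[C@@]1(CCC=C(C)C)C[C@@H]1CC/C(C)=C/CCCl
F7 | step 3 | (1S,4R)-camphanate of 9 | O=C(O[C@]1(CCC=C(C)C)C[C@H]1CC/C(C)=C/CCCl)[C@@]23CC[C@@](C)(C(=O)O2)C3(C)C
F8 | step 3 | (1S,4R)-camphanate of the (1S,2S)-cyclopropanol | O=C(O[C@@]1(CCC=C(C)C)C[C@@H]1CC/C(C)=C/CCCl)[C@@]23CC[C@@](C)(C(=O)O2)C3(C)C
F9 | step 9 | methyl (5E)-6-methyl-8-[(1R,2R)-2-(4-methylpent-3-en-1-yl)-2-(triethylsilyloxy)cyclopropyl]-2-(triphenyl-λ5-phosphanylidene)oct-5-enoate | CC[Si](CC)(CC)O[C@]1(CCC=C(C)C)C[C@H]1CC/C(C)=C/CCC(C(=O)OC)=P(c2ccccc2)(c2ccccc2)c2ccccc2
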